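The carbocycle is cut at C4–C4a. Ring A has one unsubstituted carbon, C5, lying between the ring-fusion carbon C4a and the methoxy-bearing C6. An aryne spanning C4a and C5 is therefore biased, by that oxygen and by the tether, to accept carbon at C4a and to finish with hydrogen on C5. In one operation LiN(i-Pr)2 makes the kinetic enolate of an open-chain methyl ketone and the ring A aryne, and the enolate carbon closes the six-membered ring as the C3 ketone, leaving C1 and C2 untouched. The precursor is a (3S,4S)-4,4-diaryl-3-methylbutan-2-one with bromine on C5 and both phenols silylated.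

Key step: step 10

Remark on the chemistry (assumptions): locants C1–C8a are those of the target's 1,2-dihydronaphthalene and are kept for all intermediates (ring A = fused benzene ring C4a–C8a, ring B = aryl group on C1); the target is (1S,2S) with ring B and the C2 methyl group cis; TBS = tert-butyldimethylsilyl, TBSO = its oxy substituent, Tol = 4-methylphenyl; the enamine step is assumed to show the relative topicity of prolinol-ether Michael additions to nitroalkenes.

Step 1
Reactants: 1 2,6-dimethoxyphenol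
Product: 2 tert-butyl(2,6-dimethoxyphenoxy)dimethylsilane
Conditions: TBSCl, imidazole, DMF, rt
Reagents that add atoms: tert-butyldimethylsilyl chloride, CC(C)(C)[Si](C)(C)Cl
Why: Imidazole-promoted O-silylation of a phenol; the hindered aryl silyl ether should withstand organolithium, Grignard and amide reagents and can be removed at the end with fluoride, so that the acid-sensitive product never meets acid.

Step 2
Reactants: 2 tert-butyl(2,6-dimethoxyphenoxy)dimethylsilane
Product: 3 tert-butyl(3,5-dibromo-2,6-dimethoxyphenoxy)dimethylsilane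
Conditions: NBS (2.1 equiv), MeCN, 0 °C to rt
Reagents that add atoms: N-bromosuccinimide, O=C1CCC(=O)N1Br
Why: Electrophilic aromatic bromination: the two ring positions that are each ortho to one methoxy group and para to the other are the activated ones, whereas the position para to the silyloxy group is served only by an oxygen twisted out of conjugation by its two ortho neighbours, so the symmetrical dibromide is expected.

Step 3
Reactants: 4 4-hydroxy-3,5-dimethoxybenzaldehyde (syringaldehyde)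
Product: 5 3,5-dimethoxy-4-(oxan-2-yloxy)benzaldehyde (racemic acetal)
Conditions: 3,4-dihydro-2H-pyran, pyridinium 4-methylbenzenesulfonate (cat.), CH2Cl2, rt
Reagents that add atoms: 3,4-dihydro-2H-pyran, C1=COCCC1
Why: Acid-catalysed addition of the phenol to the enol ether (tetrahydropyranyl acetal formation) masks the acidic OH for the organolithium step with a group that the mild acid of step 5 removes again.

Step 4
Reactants: 3 tert-butyl(3,5-dibromo-2,6-dimethoxyphenoxy)dimethylsilane; 5 3,5-dimethoxy-4-(oxan-2-yloxy)benzaldehyde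
Product: 7 [5-bromo-2,4-dimethoxy-3-(TBSO)phenyl][3,5-dimethoxy-4-(oxan-2-yloxy)phenyl]methanol (mixture of stereoisomers), via aryllithium 6 (not isolated)
Conditions: n-BuLi (1.0 equiv), THF, −78 °C; 5, −78 to −40 °C; then H2O
Reagents that add atoms: none
Why: Bromine–lithium exchange at one of the two equivalent bromides (the aryllithium has a methoxy group beside it and no ortho halide, so it cannot eliminate) followed by 1,2-addition to the aldehyde joins rings A and B, and the second bromine stays as the later aryne handle on C5.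

Step 5
Reactants: 7 [5-bromo-2,4-dimethoxy-3-(TBSO)phenyl][3,5-dimethoxy-4-(oxan-2-yloxy)phenyl]methanol
Product: 8 4-{[5-bromo-2,4-dimethoxy-3-(TBSO)phenyl](4-methylbenzenesulfonyl)methyl}-2,6-dimethoxyphenol (racemic)
Conditions: TolSO2Na (3 equiv), HCO2H/H2O/THF, rt
Reagents that add atoms: sodium 4-methylbenzenesulfinate, [Na+].[O-]S(=O)c1ccc(C)cc1
Why: Acid ionises the doubly activated benzhydrol and the sulfinate is alkylated at sulfur (unimolecular substitution through the benzhydryl cation), while the same aqueous acid hydrolyses the aryl acetal and should leave the more robust aryl silyl ether in place.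

Step 6
Reactants: 8 4-{[5-bromo-2,4-dimethoxy-3-(TBSO)phenyl](4-methylbenzenesulfonyl)methyl}-2,6-dimethoxyphenol; 9 propanal
Product: 11 (2S,3S)-3-[5-bromo-2,4-dimethoxy-3-(TBSO)phenyl]-3-(4-hydroxy-3,5-dimethoxyphenyl)-2-methylpropanal, via quinone methide 10 (not isolated)
Conditions: 9 (4 equiv), (R)-2-[diphenyl(trimethylsilyloxy)methyl]pyrrolidine (20 mol %), NaHCO3 (aq)/CH2Cl2, 0 °C to rt
Reagents that add atoms: none
Why: Base releases the para-quinone methide by loss of sulfinate and the enamine of propanal adds to its exocyclic carbon (enamine-catalysed 1,6-conjugate addition): the (R)-diphenyl(silyloxy)methyl group shields one face of the (E)-enamine so that C2 should form as S, and an open transition state with the quinoid ring synclinal and ring A antiperiplanar to the enamine double bond should set C1 as S, the arrangement that becomes 1,2-cis in the ring.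

Step 7
Reactants: 11 (2S,3S)-3-[5-bromo-2,4-dimethoxy-3-(TBSO)phenyl]-3-(4-hydroxy-3,5-dimethoxyphenyl)-2-methylpropanal
Product: 12 (2S,3S)-3-[5-bromo-2,4-dimethoxy-3-(TBSO)phenyl]-3-[3,5-dimethoxy-4-(TBSO)phenyl]-2-methylpropanal
Conditions: TBSCl, imidazole, DMF, 0 °C to rt
Reagents that add atoms: tert-butyldimethylsilyl chloride, CC(C)(C)[Si](C)(C)Cl
Why: Imidazole-promoted silylation of the ring B phenol under conditions too weakly basic to enolise the α-branched aldehyde, so C2 is kept and both phenols carry the same fluoride-labile group.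

Step 8
Reactants: 12 (2S,3S)-3-[5-bromo-2,4-dimethoxy-3-(TBSO)phenyl]-3-[3,5-dimethoxy-4-(TBSO)phenyl]-2-methylpropanal
Product: 13 (3S,4S)-4-[5-bromo-2,4-dimethoxy-3-(TBSO)phenyl]-4-[3,5-dimethoxy-4-(TBSO)phenyl]-3-methylbutan-2-ol (both carbinol epimers)
Conditions: MeMgBr, THF, −78 °C; then H2O
Reagents that add atoms: methylmagnesium bromide, C[Mg]Br
Why: Grignard 1,2-addition to the aldehyde at low temperature outruns enolisation, so C2 is kept, and the new carbinol centre may form as a mixture because the next step removes it.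

Step 9
Reactants: 13 (3S,4S)-4-[5-bromo-2,4-dimethoxy-3-(TBSO)phenyl]-4-[3,5-dimethoxy-4-(TBSO)phenyl]-3-methylbutan-2-ol
Product: 14 (3S,4S)-4-[5-bromo-2,4-dimethoxy-3-(TBSO)phenyl]-4-[3,5-dimethoxy-4-(TBSO)phenyl]-3-methylbutan-2-one
Conditions: Dess–Martin periodinane, CH2Cl2, 0 °C to rt
Reagents that add atoms: none
Why: Dess–Martin oxidation of the secondary alcohol under near-neutral conditions gives the methyl ketone without enolising the adjacent C2 centre.

Step 10
Reactants: 14 (3S,4S)-4-[5-bromo-2,4-dimethoxy-3-(TBSO)phenyl]-4-[3,5-dimethoxy-4-(TBSO)phenyl]-3-methylbutan-2-one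
Product: 18 (3S,4S)-6-(TBSO)-4-[3,5-dimethoxy-4-(TBSO)phenyl]-5,7-dimethoxy-3-methyl-3,4-dihydronaphthalen-2(1H)-one, via kinetic lithium enolate 15 (not isolated), via aryne 16 (not isolated), via conjugated lithium enolate 17 (not isolated)
Conditions: LiN(i-Pr)2 (3.5 equiv), THF, −78 °C, then −78 to −20 °C; AcOH/THF, −78 °C
Reagents that add atoms: none
Why: At −78 °C the base removes a proton from the ketone methyl group, the least hindered α-site, to give enolate 15; on warming, more base removes the only ring A proton, C4a–H next to bromine, loss of LiBr gives the C4a–C5 aryne 16, and the enolate carbon C4 attacks C4a to form the C4–C4a bond while C5 picks up a proton. This is the known ring-forming addition of ketone enolates to arynes generated from aryl halides with lithium amide bases. The carbocycle closes in a 6-(enolendo)-exo-dig mode, and no other ring size is within reach because the tether starts at C8a, ortho to C4a. No stereocentre is created and C1 and C2 should stay as they are: with excess base there is no free ketone to equilibrate the enolate, and the product is stored as the conjugated C3–C4 enolate 17 until the cold acetic acid quench. The selectivities needed are attack at C4a and not C5 (fixed by the tether and reinforced by the C6 methoxy group, which stabilises negative charge building up on C5 inductively), bond formation through carbon and not oxygen of the enolate (favoured by the lithium counter-ion in THF) and reaction on ring A only (ring B carries no halide).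

Step 11
Reactants: 18 (3S,4S)-6-(TBSO)-4-[3,5-dimethoxy-4-(TBSO)phenyl]-5,7-dimethoxy-3-methyl-3,4-dihydronaphthalen-2(1H)-one
Product: 20 (3S,4S)-6-(TBSO)-4-[3,5-dimethoxy-4-(TBSO)phenyl]-5,7-dimethoxy-3-methyl-3,4-dihydronaphthalen-2-yl trifluoromethanesulfonate, via potassium enolate 19 (not isolated)
Conditions: KN(SiMe3)2 (1.1 equiv), THF, −78 °C; PhNTf2, −78 to 0 °C; cold 0.5 M HCl wash
Reagents that add atoms: N-phenylbis(trifluoromethanesulfonimide), FC(F)(F)S(=O)(=O)N(c1ccccc1)S(=O)(=O)C(F)(F)F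
Why: Deprotonation occurs at the benzylic C4 methylene, by far the most acidic α-site of a 2-tetralone, and O-sulfonylation of the conjugated enolate (enol triflate formation) fixes the double bond at C3=C4 without touching C2.

Step 12
Reactants: 20 (3S,4S)-6-(TBSO)-4-[3,5-dimethoxy-4-(TBSO)phenyl]-5,7-dimethoxy-3-methyl-3,4-dihydronaphthalen-2-yl trifluoromethanesulfonate
Product: 21 (1S,2S)-7-(TBSO)-1-[3,5-dimethoxy-4-(TBSO)phenyl]-6,8-dimethoxy-2,3-dimethyl-1,2-dihydronaphthalene
Conditions: MeMgBr (2.5 equiv), Fe(acac)3 (10 mol %), THF/NMP, −30 to 0 °C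
Reagents that add atoms: methylmagnesium bromide, C[Mg]Br
Why: Iron-catalysed cross-coupling of an alkenyl triflate with a methyl Grignard reagent (Kumada type) should replace the triflate on C3 by methyl with the C3=C4 double bond held in place, under cold conditions that aryl silyl ethers and the C1 and C2 centres tolerate.

Step 13
Reactants: 21 (1S,2S)-7-(TBSO)-1-[3,5-dimethoxy-4-(TBSO)phenyl]-6,8-dimethoxy-2,3-dimethyl-1,2-dihydronaphthalene
Product: 22 4-[(1S,2S)-7-hydroxy-6,8-dimethoxy-2,3-dimethyl-1,2-dihydronaphthalen-1-yl]-2,6-dimethoxyphenol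
Conditions: Bu4NF, AcOH, THF, 0 °C, argon
Reagents that add atoms: none
Why: Fluoride-induced cleavage of both aryl silyl ethers, buffered with acetic acid, frees the two phenols without strong acid or base, which the electron-rich styrene unit (C3=C4 conjugated to ring A, with the C7 oxygen para to C4a) might not survive.

Compound list
1 | 2,6-dimethoxyphenol | COc1cccc(OC)c1O | starting material
2 | tert-butyl(2,6-dimethoxyphenoxy)dimethylsilane | COc1cccc(OC)c1O[Si](C)(C)C(C)(C)C | intermediate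
3 | tert-butyl(3,5-dibromo-2,6-dimethoxyphenoxy)dimethylsilane | COc1c(Br)cc(Br)c(OC)c1O[Si](C)(C)C(C)(C)C | intermediate
4 | 4-hydroxy-3,5-dimethoxybenzaldehyde (syringaldehyde) | COc1cc(C=O)cc(OC)c1O | starting material
5 | 3,5-dimethoxy-4-(oxan-2-yloxy)benzaldehyde (racemic acetal) | COc1cc(C=O)cc(OC)c1OC1CCCCO1 | intermediate
6 | [5-bromo-2,4-dimethoxy-3-(TBSO)phenyl]lithium (formed in the flask) | [Li]c1cc(Br)c(OC)c(O[Si](C)(C)C(C)(C)C)c1OC | intermediate
7 | [5-bromo-2,4-dimethoxy-3-(TBSO)phenyl][3,5-dimethoxy-4-(oxan-2-yloxy)phenyl]methanol (mixture of stereoisomers) | COc1cc(C(O)c2cc(Br)c(OC)c(O[Si](C)(C)C(C)(C)C)c2OC)cc(OC)c1OC1CCCCO1 | intermediate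
8 | 4-{[5-bromo-2,4-dimethoxy-3-(TBSO)phenyl](4-methylbenzenesulfonyl)methyl}-2,6-dimethoxyphenol (racemic) | COc1cc(C(c2cc(Br)c(OC)c(O[Si](C)(C)C(C)(C)C)c2OC)S(=O)(=O)c2ccc(C)cc2)cc(OC)c1O | intermediate
9 | propanal | CCC=O | starting material
10 | 4-{[5-bromo-2,4-dimethoxy-3-(TBSO)phenyl]methylidene}-2,6-dimethoxycyclohexa-2,5-dien-1-one (quinone methide, formed in the flask) | COC1=CC(=Cc2cc(Br)c(OC)c(O[Si](C)(C)C(C)(C)C)c2OC)C=C(OC)C1=O | intermediate
11 | (2S,3S)-3-[5-bromo-2,4-dimethoxy-3-(TBSO)phenyl]-3-(4-hydroxy-3,5-dimethoxyphenyl)-2-methylpropanal | COc1cc([C@H]([C@H](C)C=O)c2cc(Br)c(OC)c(O[Si](C)(C)C(C)(C)C)c2OC)cc(OC)c1O | intermediate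
12 | (2S,3S)-3-[5-bromo-2,4-dimethoxy-3-(TBSO)phenyl]-3-[3,5-dimethoxy-4-(TBSO)phenyl]-2-methylpropanal | COc1cc([C@H]([C@H](C)C=O)c2cc(Br)c(OC)c(O[Si](C)(C)C(C)(C)C)c2OC)cc(OC)c1O[Si](C)(C)C(C)(C)C | intermediate
13 | (3S,4S)-4-[5-bromo-2,4-dimethoxy-3-(TBSO)phenyl]-4-[3,5-dimethoxy-4-(TBSO)phenyl]-3-methylbutan-2-ol (both carbinol epimers) | COc1cc([C@H]([C@H](C)C(C)O)c2cc(Br)c(OC)c(O[Si](C)(C)C(C)(C)C)c2OC)cc(OC)c1O[Si](C)(C)C(C)(C)C | intermediate
14 | (3S,4S)-4-[5-bromo-2,4-dimethoxy-3-(TBSO)phenyl]-4-[3,5-dimethoxy-4-(TBSO)phenyl]-3-methylbutan-2-one (precursor of the key step) | COc1cc([C@H]([C@H](C)C(C)=O)c2cc(Br)c(OC)c(O[Si](C)(C)C(C)(C)C)c2OC)cc(OC)c1O[Si](C)(C)C(C)(C)C | intermediate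
15 | lithium enolate of 14 at the methyl group, lithium (3S,4S)-4,4-diaryl-3-methylbut-1-en-2-olate (formed in the flask) | COc1cc([C@H]([C@H](C)C(=C)O[Li])c2cc(Br)c(OC)c(O[Si](C)(C)C(C)(C)C)c2OC)cc(OC)c1O[Si](C)(C)C(C)(C)C | intermediate
16 | enolate 15 after loss of H (C4a) and Br (C5): ring A as the C4a–C5 aryne (formed in the flask) | COc1cc([C@H]([C@H](C)C(=C)O[Li])C2=C(OC)C(O[Si](C)(C)C(C)(C)C)=C(OC)C#C2)cc(OC)c1O[Si](C)(C)C(C)(C)C | intermediate
17 | lithium C3–C4 enolate of tetralone 18 (formed in the flask) | COc1cc([C@H]2c3c(cc(OC)c(O[Si](C)(C)C(C)(C)C)c3OC)C=C(O[Li])[C@H]2C)cc(OC)c1O[Si](C)(C)C(C)(C)C | intermediate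
18 | (3S,4S)-6-(TBSO)-4-[3,5-dimethoxy-4-(TBSO)phenyl]-5,7-dimethoxy-3-methyl-3,4-dihydronaphthalen-2(1H)-one (in target locants the (1S,2S)-1-aryl-2-methyl-3-oxotetralin) | COc1cc([C@H]2c3c(cc(OC)c(O[Si](C)(C)C(C)(C)C)c3OC)CC(=O)[C@H]2C)cc(OC)c1O[Si](C)(C)C(C)(C)C | intermediate
19 | potassium C3–C4 enolate of 18 (formed in the flask) | COc1cc([C@H]2c3c(cc(OC)c(O[Si](C)(C)C(C)(C)C)c3OC)C=C(O[K])[C@H]2C)cc(OC)c1O[Si](C)(C)C(C)(C)C | intermediate
20 | (3S,4S)-6-(TBSO)-4-[3,5-dimethoxy-4-(TBSO)phenyl]-5,7-dimethoxy-3-methyl-3,4-dihydronaphthalen-2-yl trifluoromethanesulfonate | COc1cc([C@H]2c3c(cc(OC)c(O[Si](C)(C)C(C)(C)C)c3OC)C=C(OS(=O)(=O)C(F)(F)F)[C@H]2C)cc(OC)c1O[Si](C)(C)C(C)(C)C | intermediate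
21 | (1S,2S)-7-(TBSO)-1-[3,5-dimethoxy-4-(TBSO)phenyl]-6,8-dimethoxy-2,3-dimethyl-1,2-dihydronaphthalene | COc1cc([C@H]2c3c(cc(OC)c(O[Si](C)(C)C(C)(C)C)c3OC)C=C(C)[C@H]2C)cc(OC)c1O[Si](C)(C)C(C)(C)C | intermediate
22 | 4-[(1S,2S)-7-hydroxy-6,8-dimethoxy-2,3-dimethyl-1,2-dihydronaphthalen-1-yl]-2,6-dimethoxyphenol | COc1cc([C@H]2c3c(cc(OC)c(O)c3OC)C=C(C)[C@H]2C)cc(OC)c1O | target

Total step count: 13. Longest linear sequence: 12 steps (from 1 through steps 1, 2 and 4–13; step 3 prepares the ring B aldehyde).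

Steps most likely to fail

1. Step 10 (key step). Removal of the C4a proton, which is flanked by bromine and the branched side chain, may be slow. The base could then add to the aryne, the enolate could close through oxygen, or the enolate could equilibrate and erode C2. The fallback sets out from 1, uses 5 and 9, and returns at 18. It moves the halogen to C4a so that the same C4–C4a bond is made by palladium-catalysed enolate arylation and no aryne is needed. Bromination of 1 para to the hydroxy group (NBS, CH2Cl2, 0 °C) gives 4-bromo-2,6-dimethoxyphenol F1, which is also an article of commerce, and silylation as in step 1 gives (4-bromo-2,6-dimethoxyphenoxy)(tert-butyl)dimethylsilane F2. LiN(i-Pr)2 in THF at −78 °C removes the proton between bromine and methoxy to give aryllithium F3, which is trapped in the cold with 5 to give carbinol F4. The operations of steps 5 to 9 then lead through sulfone F5, quinone methide F6 (in the flask), aldehyde F7, bis-silyl ether F8 and alcohol F9 to C4a-bromo ketone F10. Pd(OAc)2, 2-dicyclohexylphosphino-2′,4′,6′-triisopropylbiphenyl and K3PO4 in toluene at 80 °C should then join the methyl ketone enolate to C4a (intramolecular ketone α-arylation) and give 18.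

2. Step 6. The two faces of the quinone methide carbon may be poorly distinguished, so that C1 forms as a mixture or in the opposite sense, or the quinone methide may hydrate or oligomerise before the enamine captures it. The fallback sets out from 4 and from aryllithium 6 and returns at 12. It sets the two centres one after the other under control of an oxazolidinone auxiliary. Silylation of 4 gives 3,5-dimethoxy-4-(TBSO)benzaldehyde F11. Horner–Wadsworth–Emmons reaction with (S)-3-[(diethoxyphosphoryl)acetyl]-4-phenyl-1,3-oxazolidin-2-one (LiCl, i-Pr2NEt, MeCN) gives (E)-enoyl imide F12. Aryllithium 6 is converted with MgBr2·OEt2 into aryl Grignard reagent F13, which in the presence of CuBr·SMe2 (THF, −40 to −20 °C) should add to the chelated s-cis enoyl imide from the face opposite the phenyl group and give (3S)-diaryl imide F14, setting C1. NaN(SiMe3)2 and MeI at −78 °C should then methylate the chelated (Z)-enolate anti to the same phenyl group and give (2S,3S)-methyl imide F15, setting C2. LiBH4 removes the auxiliary to give primary alcohol F16, and Dess–Martin oxidation gives 12.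

3. Step 5. The benzhydryl cation may alkylate a second electron-rich ring and give oligomers, or the silyl ether may be lost in the acidic medium. The fallback sets out from 7 and returns at 10, which then enters step 6 without added base. Ionic hydrogenation of 7 (Et3SiH, CF3CO2H, CH2Cl2, 0 °C) reduces the carbinol and removes the acetal to give diarylmethane phenol F17. Oxidation with Ag2O in CH2Cl2 (dehydrogenation of a para-alkylphenol) should give quinone methide 10 as a filtered solution, to which 9 and the amine catalyst are added directly.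

Further compounds
F1 | step 10 | 4-bromo-2,6-dimethoxyphenol | COc1cc(Br)cc(OC)c1O
F2 | step 10 | (4-bromo-2,6-dimethoxyphenoxy)(tert-butyl)dimethylsilane | COc1cc(Br)cc(OC)c1O[Si](C)(C)C(C)(C)C
F3 | step 10 | [6-bromo-2,4-dimethoxy-3-(TBSO)phenyl]lithium | [Li]c1c(Br)cc(OC)c(O[Si](C)(C)C(C)(C)C)c1OC
F4 | step 10 | [6-bromo-2,4-dimethoxy-3-(TBSO)phenyl][3,5-dimethoxy-4-(oxan-2-yloxy)phenyl]methanol | COc1cc(C(O)c2c(Br)cc(OC)c(O[Si](C)(C)C(C)(C)C)c2OC)cc(OC)c1OC1CCCCO1
F5 | step 10 | 4-{[6-bromo-2,4-dimethoxy-3-(TBSO)phenyl](4-methylbenzenesulfonyl)methyl}-2,6-dimethoxyphenol | COc1cc(C(c2c(Br)cc(OC)c(O[Si](C)(C)C(C)(C)C)c2OC)S(=O)(=O)c2ccc(C)cc2)cc(OC)c1O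
F6 | step 10 | 4-{[6-bromo-2,4-dimethoxy-3-(TBSO)phenyl]methylidene}-2,6-dimethoxycyclohexa-2,5-dien-1-one | COC1=CC(=Cc2c(Br)cc(OC)c(O[Si](C)(C)C(C)(C)C)c2OC)C=C(OC)C1=O
F7 | step 10 | (2S,3S)-3-[6-bromo-2,4-dimethoxy-3-(TBSO)phenyl]-3-(4-hydroxy-3,5-dimethoxyphenyl)-2-methylpropanal | COc1cc([C@H]([C@H](C)C=O)c2c(Br)cc(OC)c(O[Si](C)(C)C(C)(C)C)c2OC)cc(OC)c1O
F8 | step 10 | (2S,3S)-3-[6-bromo-2,4-dimethoxy-3-(TBSO)phenyl]-3-[3,5-dimethoxy-4-(TBSO)phenyl]-2-methylpropanal | COc1cc([C@H]([C@H](C)C=O)c2c(Br)cc(OC)c(O[Si](C)(C)C(C)(C)C)c2OC)cc(OC)c1O[Si](C)(C)C(C)(C)C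
F9 | step 10 | (3S,4S)-4-[6-bromo-2,4-dimethoxy-3-(TBSO)phenyl]-4-[3,5-dimethoxy-4-(TBSO)phenyl]-3-methylbutan-2-ol (both carbinol epimers) | COc1cc([C@H]([C@H](C)C(C)O)c2c(Br)cc(OC)c(O[Si](C)(C)C(C)(C)C)c2OC)cc(OC)c1O[Si](C)(C)C(C)(C)C
F10 | step 10 | (3S,4S)-4-[6-bromo-2,4-dimethoxy-3-(TBSO)phenyl]-4-[3,5-dimethoxy-4-(TBSO)phenyl]-3-methylbutan-2-one | COc1cc([C@H]([C@H](C)C(C)=O)c2c(Br)cc(OC)c(O[Si](C)(C)C(C)(C)C)c2OC)cc(OC)c1O[Si](C)(C)C(C)(C)C
F11 | step 6 | 3,5-dimethoxy-4-(TBSO)benzaldehyde | COc1cc(C=O)cc(OC)c1O[Si](C)(C)C(C)(C)C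
F12 | step 6 | (4S)-3-{(2E)-3-[3,5-dimethoxy-4-(TBSO)phenyl]prop-2-enoyl}-4-phenyl-1,3-oxazolidin-2-one | O=C1OC[C@H](c2ccccc2)N1C(=O)/C=C/c1cc(OC)c(O[Si](C)(C)C(C)(C)C)c(OC)c1
F13 | step 6 | [5-bromo-2,4-dimethoxy-3-(TBSO)phenyl]magnesium bromide | Br[Mg]c1cc(Br)c(OC)c(O[Si](C)(C)C(C)(C)C)c1OC
F14 | step 6 | (4S)-3-{(3S)-3-[5-bromo-2,4-dimethoxy-3-(TBSO)phenyl]-3-[3,5-dimethoxy-4-(TBSO)phenyl]propanoyl}-4-phenyl-1,3-oxazolidin-2-one | O=C1OC[C@H](c2ccccc2)N1C(=O)C[C@H](c1cc(Br)c(OC)c(O[Si](C)(C)C(C)(C)C)c1OC)c1cc(OC)c(O[Si](C)(C)C(C)(C)C)c(OC)c1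
F15 | step 6 | (4S)-3-{(2S,3S)-3-[5-bromo-2,4-dimethoxy-3-(TBSO)phenyl]-3-[3,5-dimethoxy-4-(TBSO)phenyl]-2-methylpropanoyl}-4-phenyl-1,3-oxazolidin-2-one | O=C1OC[C@H](c2ccccc2)N1C(=O)[C@@H](C)[C@H](c1cc(Br)c(OC)c(O[Si](C)(C)C(C)(C)C)c1OC)c1cc(OC)c(O[Si](C)(C)C(C)(C)C)c(OC)c1
F16 | step 6 | (2S,3S)-3-[5-bromo-2,4-dimethoxy-3-(TBSO)phenyl]-3-[3,5-dimethoxy-4-(TBSO)phenyl]-2-methylpropan-1-ol | OC[C@@H](C)[C@H](c1cc(Br)c(OC)c(O[Si](C)(C)C(C)(C)C)c1OC)c1cc(OC)c(O[Si](C)(C)C(C)(C)C)c(OC)c1
F17 | step 5 | 4-{[5-bromo-2,4-dimethoxy-3-(TBSO)phenyl]methyl}-2,6-dimethoxyphenol | COc1cc(Cc2cc(Br)c(OC)c(O[Si](C)(C)C(C)(C)C)c2OC)cc(OC)c1O
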